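The route rests on one disconnection: the C9–C10 bond of the ten-membered carbocycle, where the C9 carbinol meets the acrylate carbon C10. An intramolecular Nozaki–Hiyama–Kishi reaction forms this bond in the last step; in one operation it closes the ring C1–C10, sets C9 under control of C8 and gives the target. It exploits the hydroxy-acrylate unit C9(OH)–C10(CO2Me)=C1 and the three cis elements of the ring (C1=C10, cis-epoxide C2–C3, Z-C4=C5), which fold the chain. The precursor, seco-aldehyde 24, carries the finished trans-fused α-methylene lactone, the C8 epoxyangelate, a C9 aldehyde and a (Z)-2-iodoacrylate at C10.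

Key step: step 17

Remark: germacrane numbering (C1–C15, lactone C12–O–C6, ester C14) is used throughout; compounds 1, 7, 12, 15 and 18 are taken as commercial, and the indium Barbier reaction of step 10 is assumed to follow the closed chair transition state, which gives the C8 epimer that step 14 inverts.

Step 1
Reactants: 1 (Z)-3-methylpent-2-en-4-yn-1-ol
Product: 2 triethylsilyl ether of 1
Conditions: TESCl, imidazole, CH2Cl2, 0 °C
Reagents that add atoms: chlorotriethylsilane, CC[Si](Cl)(CC)CC
Why: Imidazole-promoted silylation masks the C6 hydroxyl so that only the later C1 hydroxyl can direct the Sharpless epoxidation; the Z geometry of C4=C5 is bought with 1.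

Step 2
Reactants: 2 triethylsilyl ether
Product: 4 (Z)-4-methyl-6-(triethylsilyloxy)hex-4-en-2-yn-1-ol, via lithium acetylide 3 (not isolated)
Conditions: n-BuLi, THF, −78 °C; (CH2O)n, −78 °C → rt
Reagents that add atoms: paraformaldehyde (formaldehyde), C=O
Why: Deprotonation of the terminal alkyne and addition of acetylide 3 to formaldehyde (acetylide hydroxymethylation) installs C1.

Step 3
Reactants: 4 enynol
Product: 5 (2Z,4Z)-4-methyl-6-(triethylsilyloxy)hexa-2,4-dien-1-ol
Conditions: H2 (1 atm), Pd/CaCO3 poisoned with Pb(OAc)2 (Lindlar catalyst), quinoline, EtOAc, rt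
Reagents that add atoms: none
Why: Lindlar semi-hydrogenation adds H2 syn to the alkyne and should stop at the (2Z,4Z)-diene, whose C2=C3 geometry becomes the cis-epoxide.

Step 4
Reactants: 5 dienol
Product: 6 cis-epoxy alcohol
Conditions: Ti(OiPr)4 (cat.), D-(−)-diethyl tartrate (cat.), t-BuOOH, 4 Å MS, CH2Cl2, −20 °C
Reagents that add atoms: tert-butyl hydroperoxide, CC(C)(C)OO
Why: Sharpless asymmetric epoxidation directed by the free C1 hydroxyl epoxidizes only the adjacent Z-alkene, D-(−)-tartrate delivering oxygen to the face that gives the (2R,3S) cis-epoxide (C2 and C3 of the target), while the silylated C6 oxygen cannot direct attack on C4=C5.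

Step 5
Reactants: 6 cis-epoxy alcohol; 7 methyl (triphenyl-λ5-phosphanylidene)acetate
Product: 9 (Z)-2-iodoacrylate TES ether, via epoxy aldehyde 8 (not isolated)
Conditions: Dess–Martin periodinane, pyridine, CH2Cl2, 0 °C; crude 8 added to 7 + NIS (CH2Cl2, −20 °C), then rt
Reagents that add atoms: N-iodosuccinimide, O=C1CCC(=O)N1I
Why: Dess–Martin oxidation gives cis-epoxy aldehyde 8, which reacts crude in a Wittig reaction with the iodo-ylide formed from 7 and NIS; the stabilized ylide places the ester trans to the epoxide and so gives the (Z)-2-iodoacrylate needed for a ring-cis C1=C10.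

Step 6
Reactants: 9 (Z)-2-iodoacrylate TES ether
Product: 10 Z-enal
Conditions: (COCl)2, DMSO, CH2Cl2, −78 → −40 °C; Et3N, −78 → 0 °C
Reagents that add atoms: none
Why: Under Swern conditions the chlorosulfonium reagent cleaves the primary triethylsilyl ether and oxidizes it in the same operation (Swern oxidation of a primary TES ether), and cold addition of the amine should keep the Z-enal from isomerizing.

Step 7
Reactants: 10 Z-enal
Product: 11 (S)-divinyl carbinol
Conditions: (CH2=CH)2Zn, (−)-3-exo-morpholinoisoborneol (10 mol%), toluene, −30 °C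
Reagents that add atoms: divinylzinc, C=C[Zn]C=C
Why: Amino-alcohol-catalysed enantioselective addition of an alkenylzinc reagent to the aldehyde sets C6 by reagent control (by analogy with dialkylzinc additions the (−)-ligand should give the S carbinol), and material from the minor epoxide enantiomer becomes a separable diastereomer.

Step 8
Reactants: 11 (S)-divinyl carbinol; 12 2-(bromomethyl)prop-2-enoic acid
Product: 13 2-(bromomethyl)acrylate ester of 11
Conditions: N,N'-diisopropylcarbodiimide, DMAP (cat.), CH2Cl2, 0 °C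
Reagents that add atoms: none
Why: Steglich esterification at 0 °C acylates the secondary alcohol with acid 12 without displacing the allylic bromide.

Step 9
Reactants: 13 2-(bromomethyl)acrylate ester
Product: 14 3-(bromomethyl)butenolide
Conditions: second-generation Grubbs catalyst [(H2IMes)(PCy3)Cl2Ru=CHPh, 5 mol%], CH2Cl2, 40 °C
Reagents that add atoms: none
Why: Ring-closing metathesis between the acrylate and the terminal vinyl group closes the five-membered butenolide with loss of ethene, the trisubstituted C4=C5 and iodoacrylate alkenes being too hindered to compete.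

Step 10
Reactants: 14 3-(bromomethyl)butenolide; 15 (tert-butyldimethylsilyloxy)acetaldehyde
Product: 17 8R carbinol of the trans-fused α-methylene lactone, via allylindium dibromide 16 (not isolated)
Conditions: In powder, THF/H2O, rt
Reagents that add atoms: none
Why: Indium inserts into the allylic bromide and allylindium 16 adds to aldehyde 15 through C7 (Barbier allylation, chair Zimmerman–Traxler transition state) on the face anti to the C6 side chain, which sets the trans-lactone (C7), regenerates the exocyclic methylene and should give the 8R carbinol that step 14 inverts.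

Step 11
Reactants: 18 methyl angelate
Product: 19 (Z)-2-methylbut-2-en-1-ol
Conditions: i-Bu2AlH, CH2Cl2, −78 → 0 °C
Reagents that add atoms: none
Why: Hydride 1,2-reduction of the ester gives the allylic alcohol and keeps the Z geometry.

Step 12
Reactants: 19 (Z)-2-methylbut-2-en-1-ol
Product: 20 (2S,3R)-epoxy alcohol
Conditions: Ti(OiPr)4 (cat.), L-(+)-diethyl tartrate (cat.), t-BuOOH, 4 Å MS, CH2Cl2, −20 °C
Reagents that add atoms: tert-butyl hydroperoxide, CC(C)(C)OO
Why: Sharpless asymmetric epoxidation with L-(+)-tartrate should deliver oxygen to the face that gives the (2S,3R) epoxy alcohol, which corresponds to the (2R,3R) acid.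

Step 13
Reactants: 20 (2S,3R)-epoxy alcohol
Product: 21 (2R,3R)-2,3-dimethyloxirane-2-carboxylic acid
Conditions: RuCl3·xH2O (cat.), NaIO4, CCl4/MeCN/H2O, rt
Reagents that add atoms: sodium periodate, [Na+].[O-][I](=O)(=O)=O; water, O
Why: Catalytically generated ruthenium tetroxide oxidizes the primary epoxy alcohol to the glycidic acid without opening the epoxide.

Step 14
Reactants: 17 8R carbinol; 21 (2R,3R)-2,3-dimethyloxirane-2-carboxylic acid
Product: 22 8S epoxyangelate TBS ether
Conditions: PPh3, DIAD, THF, 0 °C → rt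
Reagents that add atoms: none
Why: Mitsunobu esterification turns the C8 hydroxyl into an oxyphosphonium leaving group that the carboxylate of 21 displaces with inversion (SN2), converting the 8R alcohol into the 8S ester in one operation.

Step 15
Reactants: 22 8S epoxyangelate TBS ether
Product: 23 C9 primary alcohol
Conditions: HF·pyridine, pyridine, THF, 0 °C
Reagents that add atoms: none
Why: Buffered fluoride desilylation removes the primary TBS ether under weakly acidic conditions that should suppress acyl migration from O8 to O9 and spare the epoxides.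

Step 16
Reactants: 23 C9 primary alcohol
Product: 24 seco-aldehyde
Conditions: Dess–Martin periodinane, pyridine, CH2Cl2, 0 °C
Reagents that add atoms: none
Why: Buffered Dess–Martin oxidation gives the α-acyloxy aldehyde without epimerizing C8; it is used at once.

Step 17
Reactants: 24 seco-aldehyde
Product: 26 CNP0291485.1, via alkenylchromium dichloride 25 (not isolated)
Conditions: CrCl2 (excess), NiCl2 (cat.), degassed DMSO/THF, rt, slow addition to 2 mM
Reagents that add atoms: none
Why: Zerovalent nickel (formed from NiCl2 and CrCl2) inserts into the C10–I bond with retention, transmetalation gives the σ-alkenylchromium 25 (trivalent chromium), and this adds to the C9 aldehyde to form the C9–C10 bond as a chromium alkoxide. The closest known reaction type is the Nozaki–Hiyama–Kishi macrocyclization of an alkenyl iodide onto an aldehyde, here with a 2-iodoacrylate as the alkenyl partner. The ten-membered carbocycle C1–C10 closes in a 10-exo-trig mode (carbonyl oxygen exocyclic, C1=C10 endocyclic), helped by the three cis elements (Z-C4=C5, cis-epoxide C2–C3, ring-cis C1=C10) and the trans-fused lactone, which hold C9 and C10 within reach. The new C9 stereocenter is controlled by C8: with the C8–O(acyl) bond anti to the incoming C10 (polar Felkin–Anh alignment), the tether through C7 should force the bulky chromium-bound oxygen to the outside of the ring next to H8, the orientation that gives the 9S (8,9-syn) alcohol. The step needs chemoselective insertion into C–I beside the vinyl epoxide, the α-methylene lactone and the esters, retention of the C1=C10 geometry, and ring closure over oligomerization; the easily activated electron-poor iodoacrylate, the configurationally stable alkenylchromium and high dilution should secure these.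

Compound list
1 | (Z)-3-methylpent-2-en-4-yn-1-ol | OC/C=C(/C)C#C | starting material
2 | triethyl{[(Z)-3-methylpent-2-en-4-yn-1-yl]oxy}silane | CC[Si](CC)(CC)OC/C=C(/C)C#C | intermediate
3 | lithium acetylide of 2 (lithium on the alkyne terminus) | CC[Si](CC)(CC)OC/C=C(/C)C#C[Li] | intermediate
4 | (Z)-4-methyl-6-(triethylsilyloxy)hex-4-en-2-yn-1-ol | CC[Si](CC)(CC)OC/C=C(/C)C#CCO | intermediate
5 | (2Z,4Z)-4-methyl-6-(triethylsilyloxy)hexa-2,4-dien-1-ol | CC[Si](CC)(CC)OC/C=C(/C)\C=C/CO | intermediate
6 | [(2R,3S)-3-[(Z)-4-(triethylsilyloxy)but-2-en-2-yl]oxiran-2-yl]methanol (cis-epoxide) | CC[Si](CC)(CC)OC/C=C(/C)[C@@H]1O[C@@H]1CO | intermediate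
7 | methyl (triphenyl-λ5-phosphanylidene)acetate | COC(=O)C=P(c1ccccc1)(c1ccccc1)c1ccccc1 | starting material
8 | (2S,3S)-3-[(Z)-4-(triethylsilyloxy)but-2-en-2-yl]oxirane-2-carbaldehyde (cis-epoxide) | CC[Si](CC)(CC)OC/C=C(/C)[C@@H]1O[C@@H]1C=O | intermediate
9 | methyl (Z)-2-iodo-3-[(2R,3S)-3-[(Z)-4-(triethylsilyloxy)but-2-en-2-yl]oxiran-2-yl]prop-2-enoate | CC[Si](CC)(CC)OC/C=C(/C)[C@@H]1O[C@@H]1/C=C(/C(=O)OC)I | intermediate
10 | methyl (Z)-2-iodo-3-[(2R,3S)-3-[(Z)-4-oxobut-2-en-2-yl]oxiran-2-yl]prop-2-enoate | O=C/C=C(/C)[C@@H]1O[C@@H]1/C=C(/C(=O)OC)I | intermediate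
11 | methyl (Z)-3-[(2R,3S)-3-[(2Z,4S)-4-hydroxyhexa-2,5-dien-2-yl]oxiran-2-yl]-2-iodoprop-2-enoate | O[C@@H](C=C)/C=C(/C)[C@@H]1O[C@@H]1/C=C(/C(=O)OC)I | intermediate
12 | 2-(bromomethyl)prop-2-enoic acid | C=C(CBr)C(=O)O | starting material
13 | (3S,4Z)-5-[(2S,3R)-3-[(Z)-2-iodo-3-methoxy-3-oxoprop-1-en-1-yl]oxiran-2-yl]hexa-1,4-dien-3-yl 2-(bromomethyl)prop-2-enoate | C=C(CBr)C(=O)O[C@@H](C=C)/C=C(/C)[C@@H]1O[C@@H]1/C=C(/C(=O)OC)I | intermediate
14 | methyl (Z)-3-[(2R,3S)-3-[(Z)-1-[(2R)-4-(bromomethyl)-5-oxo-2,5-dihydrofuran-2-yl]prop-1-en-2-yl]oxiran-2-yl]-2-iodoprop-2-enoate | O=C1O[C@@H](C=C1CBr)/C=C(/C)[C@@H]1O[C@@H]1/C=C(/C(=O)OC)I | intermediate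
15 | (tert-butyldimethylsilyloxy)acetaldehyde | CC(C)(C)[Si](C)(C)OCC=O | starting material
16 | allylindium dibromide derived from 14 (InBr2 in place of Br on the CH2 group) | O=C1O[C@@H](C=C1C[In](Br)Br)/C=C(/C)[C@@H]1O[C@@H]1/C=C(/C(=O)OC)I | intermediate
17 | methyl (Z)-3-[(2R,3S)-3-[(Z)-1-[(2R,3R)-3-[(1R)-2-(tert-butyldimethylsilyloxy)-1-hydroxyethyl]-4-methylidene-5-oxooxolan-2-yl]prop-1-en-2-yl]oxiran-2-yl]-2-iodoprop-2-enoate (trans-lactone, 8R) | C=C1C(=O)O[C@H](/C=C(/C)[C@@H]2O[C@@H]2/C=C(/C(=O)OC)I)[C@H]1[C@@H](O)CO[Si](C)(C)C(C)(C)C | intermediate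
18 | methyl (Z)-2-methylbut-2-enoate (methyl angelate) | C/C=C(/C)C(=O)OC | starting material
19 | (Z)-2-methylbut-2-en-1-ol | C/C=C(/C)CO | intermediate
20 | [(2S,3R)-2,3-dimethyloxiran-2-yl]methanol | OC[C@]1(C)O[C@@H]1C | intermediate
21 | (2R,3R)-2,3-dimethyloxirane-2-carboxylic acid | OC(=O)[C@]1(C)O[C@@H]1C | intermediate
22 | (1S)-2-(tert-butyldimethylsilyloxy)-1-[(2R,3S)-2-[(Z)-2-[(2S,3R)-3-[(Z)-2-iodo-3-methoxy-3-oxoprop-1-en-1-yl]oxiran-2-yl]prop-1-en-1-yl]-4-methylidene-5-oxooxolan-3-yl]ethyl (2R,3R)-2,3-dimethyloxirane-2-carboxylate | C=C1C(=O)O[C@H](/C=C(/C)[C@@H]2O[C@@H]2/C=C(/C(=O)OC)I)[C@H]1[C@H](OC(=O)[C@]2(C)O[C@@H]2C)CO[Si](C)(C)C(C)(C)C | intermediate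
23 | (1S)-2-hydroxy-1-[(2R,3S)-2-[(Z)-2-[(2S,3R)-3-[(Z)-2-iodo-3-methoxy-3-oxoprop-1-en-1-yl]oxiran-2-yl]prop-1-en-1-yl]-4-methylidene-5-oxooxolan-3-yl]ethyl (2R,3R)-2,3-dimethyloxirane-2-carboxylate | C=C1C(=O)O[C@H](/C=C(/C)[C@@H]2O[C@@H]2/C=C(/C(=O)OC)I)[C@H]1[C@H](OC(=O)[C@]2(C)O[C@@H]2C)CO | intermediate
24 | (1S)-2-oxo-1-[(2R,3S)-2-[(Z)-2-[(2S,3R)-3-[(Z)-2-iodo-3-methoxy-3-oxoprop-1-en-1-yl]oxiran-2-yl]prop-1-en-1-yl]-4-methylidene-5-oxooxolan-3-yl]ethyl (2R,3R)-2,3-dimethyloxirane-2-carboxylate (seco-aldehyde) | C=C1C(=O)O[C@H](/C=C(/C)[C@@H]2O[C@@H]2/C=C(/C(=O)OC)I)[C@H]1[C@H](OC(=O)[C@]2(C)O[C@@H]2C)C=O | intermediate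
25 | alkenylchromium dichloride derived from 24 (CrCl2 in place of I at C10) | C=C1C(=O)O[C@H](/C=C(/C)[C@@H]2O[C@@H]2/C=C(/C(=O)OC)[Cr](Cl)Cl)[C@H]1[C@H](OC(=O)[C@]2(C)O[C@@H]2C)C=O | intermediate
26 | CNP0291485.1: (2R,3S,6R,7S,8S,9S)-2,3-epoxy-9-hydroxy-8-[(2R,3R)-2,3-dimethyloxirane-2-carbonyloxy]germacra-1(10),4,11(13)-trien-12,6-olid-14-oic acid methyl ester, C1=C10 and C4=C5 both cis within the ring | C=C1C(=O)O[C@@H]2/C=C(/C)[C@@H]3O[C@@H]3/C=C(/C(=O)OC)[C@H](O)[C@@H](OC(=O)[C@]3(C)O[C@@H]3C)[C@@H]12 | target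

Total step count: 17. Longest linear sequence: 14 steps (steps 1–10 and 14–17); steps 11–13 are the side branch to acid 21.

Steps most likely to fail

Step 17. The addition to the C9 aldehyde may proceed with poor facial selectivity (Felkin-type closure giving mainly the 9R alcohol), apart from the general risk of oligomerization. The fallback sets out from 24: the same cyclization is run and the 9R epimer F1 (alone or mixed with 26) is oxidized with Dess–Martin periodinane to the C9 ketone F2. A reagent-controlled Corey–Bakshi–Shibata reduction [(S)-2-methyl-CBS-oxazaborolidine, catecholborane, −78 °C], in which the C10 alkenyl group acts as the large substituent, should then deliver hydride to the face that gives 9S. The fallback comes back to the route at 26.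

Step 14. Activation of the hindered C8 hydroxyl may lead to elimination towards C7, or the bulky and only moderately acidic epoxy acid may fail to displace the oxyphosphonium group. The fallback sets out from 17: Mitsunobu inversion with the small, more acidic chloroacetic acid gives the 8S chloroacetate F3, and thiourea with NaHCO3 in ethanol removes the chloroacetyl group selectively to give the 8S alcohol F4. Yamaguchi esterification of F4 with 21 (2,4,6-trichlorobenzoyl chloride, Et3N, then DMAP) activates the acid instead of the alcohol and so retains C8. The fallback comes back to the route at 22.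

Step 7. The catalytic vinyl transfer may give poor face selectivity at C6, or the Z-enal may isomerize under the Lewis-acidic zinc conditions. The fallback sets out from 10: addition of CH2=CHMgBr at −78 °C gives 11 mixed with its C6 epimer F5, and Dess–Martin oxidation converges both to dienone F6. Corey–Bakshi–Shibata reduction [(R)-2-methyl-CBS-oxazaborolidine, BH3·SMe2, −40 °C], with the trisubstituted alkenyl group as the large substituent, should give the S carbinol. The fallback comes back to the route at 11.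

Further compounds
F1 | step 17 | 9R epimer of 26 | C=C1C(=O)O[C@@H]2/C=C(/C)[C@@H]3O[C@@H]3/C=C(/C(=O)OC)[C@@H](O)[C@@H](OC(=O)[C@]3(C)O[C@@H]3C)[C@@H]12
F2 | step 17 | C9 ketone (9-oxo analogue of 26) | C=C1C(=O)O[C@@H]2/C=C(/C)[C@@H]3O[C@@H]3/C=C(/C(=O)OC)C(=O)[C@@H](OC(=O)[C@]3(C)O[C@@H]3C)[C@@H]12
F3 | step 14 | 8S chloroacetate (C8-inverted chloroacetate of 17) | C=C1C(=O)O[C@H](/C=C(/C)[C@@H]2O[C@@H]2/C=C(/C(=O)OC)I)[C@H]1[C@H](OC(=O)CCl)CO[Si](C)(C)C(C)(C)C
F4 | step 14 | 8S alcohol (C8 epimer of 17) | C=C1C(=O)O[C@H](/C=C(/C)[C@@H]2O[C@@H]2/C=C(/C(=O)OC)I)[C@H]1[C@H](O)CO[Si](C)(C)C(C)(C)C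
F5 | step 7 | C6 epimer of 11 (R carbinol) | O[C@H](C=C)/C=C(/C)[C@@H]1O[C@@H]1/C=C(/C(=O)OC)I
F6 | step 7 | dienone, methyl (Z)-2-iodo-3-[(2R,3S)-3-[(Z)-4-oxohexa-2,5-dien-2-yl]oxiran-2-yl]prop-2-enoate | C=CC(=O)/C=C(/C)[C@@H]1O[C@@H]1/C=C(/C(=O)OC)I
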